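Adding the two columns is the easy step: in the theta run, free monomer and monomer in chains come to 101% at 60.0 min, so within the scatter the solid monomer has dissolved by then.

| setting | theta | epsilon | flask |
|---|---|---|---|
| solid monomer | 0.50 M | 0.50 M | 0.50 M |
| transfer agent | 3.4 mM | 7.5 mM | 5.00 mM |
| initiator | 1.7 mol% | 1.7 mol% | 1.7 mol% |
| remark | run made earlier | run made earlier |  |
| time |  |  | 1.5 h |

- theta (time / min: monomer in chains / %, free monomer / %): 5.00: 0.2, 44.9; 15.0: 7.5, 73.1; 25.0: 18.2, 77.0; 40.0: 35.6, 64.1; 60.0: 52.9, 48.0; 80.0: 65.1, 34.8
- epsilon (time / min: monomer in chains / %, free monomer / %): 12.0: 4.7, 68.7; 25.0: 18.8, 76.8; 40.0: 35.2, 65.2; 50.0: 43.9, 55.9; 60.0: 51.7, 48.3; 80.0: 63.3, 36.1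

(each reading ± 0.3 percentage points)

- solid, in amounts per volume of the solution: solid monomer
- the analysis behind the earlier runs scatters by 0.3 percentage points, standard deviation
- steps under discussion: free monomer + initiator -> living end + monomer in chains; free monomer + living end -> monomer in chains + living end; living end + transfer agent -> dead chain; solid monomer <-> free monomer
- at the start none of the solid monomer is in solution

- grey: doubling the dissolution coefficient of the solid monomer, all else as stated
- blue: doubling the solubility of the solid monomer, all else as stated
- violet: doubling the amount of initiator, all else as stated

- amount of monomer in chains at 1.5 h, in percent of the solid monomer charged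
- concentration of free monomer in solution at 50 min, in percent of saturation
- the change that raises the amount of monomer in chains at 1.5 h, in percent of the solid monomer charged most ("none" if none brings more than 2 percentage points) (grey / blue / violet / none)
- amount of monomer in chains at 1.5 h, in percent of the solid monomer charged, after blue

Two colleagues read these runs differently. The first holds that the solid monomer sets the pace: at 25.0 min the theta run has 95.2% dissolved but 18.2% in chains, so faster dissolving should bring the yield forward.

The second counts turnovers. The turnover rate, the number of factors of e by which free monomer falls per minute once dissolved, is 0.0161 /min in the theta run and 0.0146 /min in the epsilon run, between 60.0 min and 80.0 min, with 2.21 times the transfer agent. This is pseudo-first-order decay on a stock of living ends.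

The flask's 5.00 mM lies between the runs, so the second colleague takes their mean, 0.0153 /min. From a mean 48.1% free at 60.0 min, the flask then has 30.4% free at 1.5 h, so 69.6% in chains.

That free monomer equals 1.19 turnovers, so the count effectively began 12.3 min late. Recovering half of this hold-up under blue gives 72.3%. Under violet, doubling the 8.50 mM of initiator and so, on this colleague's assumption, the living ends doubles the count and gives 90.8%.

The forecast sides with the second colleague at 69%, 65%, violet and 71% after blue: “Doubling initiator should roughly double living ends”.

The flask gives 69.3%, 64.6% of saturation at 50 min, and violet as the best change, with a gain of 21 percentage points against 2.7 points for blue and 1.6 points for grey; after blue it gives 72.1%.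

    free monomer + initiator → living end + monomer in chains (k = 0.420 /M/min)
    free monomer + living end → monomer in chains + living end, rate k2*[living end]*[free monomer] (k = 1.90 /M/min)
    living end + transfer agent → dead chain (kL = 0.300 /M/min)
    solid monomer ⇌ free monomer, rate k4*(cs4 - [free monomer]) while solid is left; crystals form when [free monomer] > cs4 (solubility = 0.430 M, k = 0.150 /min)

At 0.0963 h, free monomer in the flask is made 15.7 times faster than it is used up. Half of the dissolving is done by 0.0963 h, earlier than the 0.672 h for chain growth. The flask's 30.7% of free monomer at 1.50 h is 1.18 turnovers. At the same turnover rate, the same flask read at 4.0 h gains 2.29 more, which leaves 3.09% free, and it holds 4.14%.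

(The numbers in the tables were computed for substances that don't exist.)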